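**Plan**
- Retrosynthesis cuts: (i) the CH2–CH bond between the allylic CH2 of the ethylidene link and the cyclohexane CH (enolate alkylation); (ii) the bond between the ring-fusion CH and the CMe2 carbon of the seven-membered ring (key ring closure); (iii) the bond between the other ring-fusion CH and its ring CH2 (conjugate addition); (iv) the O–CMe2 and C(Me)–CH2 bonds of the benzoxepane (bis-epoxide cascade).
- Forward order: (R)-linalool gives a silyloxy cyclopentenone; a 3-methylglutarate half-ester gives a side chain ending in a 2,2-dimethyl-2,5-dihydrofuran; conjugate addition attaches the chain to the five-membered ring, the seven-membered ring is closed, the helper carbonyl is removed; geranylacetone gives the oxepane–cyclohexenone; enolate alkylation joins the halves; methyl addition, desilylation and oxidation finish.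
- Enabling feature: the CMe2 ring carbon is allylic to the exocyclic C=CH–CH2 alkene and bonded to the ring-fusion CH, which is α to a temporary carbonyl on the cyclopentane, so the bond is a tertiary allyl cation / enol silane pair. The dihydrofuran ring (not in the target) stores that cation and holds the CH2O arm cis to CMe2 (Z alkene); it is opened in the key step, and the helper carbonyl is removed in steps 14–15.
- Stereochemistry: cyclopentane carbinol from linalool; adjacent CH by anti conjugate addition; second ring-fusion CH by cis ring closure; CHMe from the half-ester; oxepane/cyclohexane fusion and angular methyl from Shi epoxidation and anti epoxide openings; side-chain CH by equilibration; cyclohexane carbinol by equatorial methyl addition.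

Key step: step 13

Remark: (R)-linalool 1 and half-ester 5 are taken as enantiomerically pure commercial materials, and the silyloxy-bearing oxepane carbon is a temporary stereocentre that becomes the ketone carbon in step 25.

Step 1
Reactants: 1 (R)-linalool
Product: 2 (1R)-1-methylcyclopent-2-en-1-ol
Conditions: second-generation Grubbs catalyst RuCl2(=CHPh)(PCy3)(H2IMes) (1 mol%), CH2Cl2, 23 °C
Reagents that add atoms: none
Why: Ring-closing metathesis of the 1,6-diene should close the cyclopentene with loss of 2-methylpropene and leaves the tertiary carbinol stereocentre of linalool untouched.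

Step 2
Reactants: 2 (1R)-1-methylcyclopent-2-en-1-ol
Product: 3 tert-butyldimethylsilyl ether of 2
Conditions: t-BuMe2SiOTf, 2,6-lutidine, CH2Cl2, 0 °C
Reagents that add atoms: tert-butyldimethylsilyl triflate, CC(C)(C)[Si](C)(C)OS(=O)(=O)C(F)(F)F
Why: Silylation of the tertiary allylic alcohol with a silyl triflate and a hindered base (protecting-group installation) should be clean, and the bulky silyl ether later directs the conjugate addition.

Step 3
Reactants: 3 silyl ether
Product: 4 (4R)-4-[(tert-butyldimethylsilyl)oxy]-4-methylcyclopent-2-en-1-one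
Conditions: Rh2(cap)4 (cap = caprolactamate, 1 mol%), t-BuOOH (70% in water), K2CO3 (cat.), CH2Cl2, 23 °C
Reagents that add atoms: tert-butyl hydroperoxide, CC(C)(C)OO
Why: Allylic oxidation with t-BuOOH under dirhodium caprolactamate catalysis should oxidise the only allylic CH2 group (the other allylic carbon is quaternary) to the carbonyl of the γ-silyloxy enone.

Step 4
Reactants: 5 methyl hydrogen (R)-3-methylglutarate
Product: 7 (4S)-4-methyloxan-2-one, via hydroxy acid 6 (not isolated)
Conditions: LiOH (1.0 equiv), MeOH, 23 °C, evaporate; LiBH4, THF, 65 °C; then 2 M HCl, 23 °C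
Reagents that add atoms: none
Why: Chemoselective LiBH4 reduction of the ester in the presence of the carboxylate, then acid lactonisation, should give the lactone, and reducing the ester arm (not the acid arm) of the R half-ester fixes the S configuration.

Step 5
Reactants: 7 (4S)-4-methyloxan-2-one
Product: 10 (4S)-4-methyl-3-methylideneoxan-2-one, via Mannich base 8 (not isolated), via methiodide 9 (not isolated)
Conditions: LiN(i-Pr)2, THF, −78 °C; CH2=NMe2+ I−, −78 → 23 °C; then MeI, MeOH, 23 °C; then NaHCO3 (aq), CH2Cl2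
Reagents that add atoms: Eschenmoser's salt (N,N-dimethylmethyleneiminium iodide), C=[N+](C)C.[I-]
Why: Mannich reaction of the lactone enolate, N-methylation and E1cB loss of trimethylamine (α-methylenation) should give the α-methylene lactone, and the stereocentre is β to the carbonyl and cannot epimerise.

Step 6
Reactants: 10 α-methylene lactone
Product: 11 (3S)-3,5-dimethyl-4-methylidenehexane-1,5-diol
Conditions: MeLi (3.2 equiv), CeCl3, THF, −78 → 0 °C
Reagents that add atoms: methyllithium, [Li]C
Why: Double 1,2-addition of the methylcerium reagent to the lactone carbonyl (the cerium reagent suppresses 1,4-addition) should give the tertiary allylic alcohol and free the primary alcohol.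

Step 7
Reactants: 11 diol
Product: 12 (4S)-6-[(tert-butyldimethylsilyl)oxy]-2,4-dimethyl-3-methylidenehexan-2-ol
Conditions: t-BuMe2SiCl, imidazole, CH2Cl2, 0 °C
Reagents that add atoms: tert-butyldimethylsilyl chloride, CC(C)(C)[Si](C)(C)Cl
Why: Silylation with the silyl chloride and imidazole should select the primary over the tertiary hydroxyl on steric grounds.

Step 8
Reactants: 12 mono-silyl ether
Product: 13 allyl ether of the tertiary alcohol of 12
Conditions: KH, allyl bromide, THF, 0 → 23 °C
Reagents that add atoms: allyl bromide, C=CCBr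
Why: Williamson etherification of the potassium tert-alkoxide with the reactive allylic bromide should give the diene needed for ring closure.

Step 9
Reactants: 13 allyl ether
Product: 14 tert-butyl{[(3S)-3-(2,2-dimethyl-2,5-dihydrofuran-3-yl)butyl]oxy}dimethylsilane
Conditions: second-generation Hoveyda–Grubbs catalyst RuCl2(=CH–C6H4-2-O-i-Pr)(H2IMes) (5 mol%), toluene, 80 °C
Reagents that add atoms: none
Why: Ring-closing metathesis of the 1,1-disubstituted alkene with the allyl ether (helped by the gem-dimethyl group) should give the 2,5-dihydrofuran, whose ring holds the future CH2O arm cis to the CMe2 carbon.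

Step 10
Reactants: 14 dihydrofuran silyl ether
Product: 15 (3S)-3-(2,2-dimethyl-2,5-dihydrofuran-3-yl)butan-1-ol
Conditions: Bu4NF, THF, 0 °C
Reagents that add atoms: none
Why: Fluoride cleavage of the primary silyl ether is a standard deprotection that leaves the cyclic allylic ether alone.

Step 11
Reactants: 15 alcohol
Product: 16 3-[(2S)-4-bromobutan-2-yl]-2,2-dimethyl-2,5-dihydrofuran
Conditions: CBr4, PPh3, CH2Cl2, 0 °C
Reagents that add atoms: carbon tetrabromide, BrC(Br)(Br)Br
Why: Appel bromination converts the primary alcohol into the bromide under neutral conditions that should not ionise the tertiary allylic ether.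

Step 12
Reactants: 16 bromide; 4 silyloxy enone
Product: 18 tert-butyl({(1R,5R)-5-[(3S)-3-(2,2-dimethyl-2,5-dihydrofuran-3-yl)butyl]-1-methyl-3-[(trimethylsilyl)oxy]cyclopent-3-en-1-yl}oxy)dimethylsilane, via Grignard reagent 17 (not isolated)
Conditions: Mg, THF, 40 °C; then CuBr·SMe2 (10 mol%), Me3SiCl, DMPU, THF, −78 °C, add 4; Et3N, pentane work-up
Reagents that add atoms: chlorotrimethylsilane, C[Si](C)(C)Cl
Why: Copper-catalysed conjugate addition of the Grignard reagent accelerated by Me3SiCl should take place anti to the silyloxy group on the neighbouring quaternary carbon, which sets the new ring stereocentre, and the enolate is trapped regiospecifically as its trimethylsilyl ether.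

Step 13
Reactants: 18 silyl enol ether with dihydrofuran
Product: 20 (1R,3aR,6S,8aR)-1-[(tert-butyldimethylsilyl)oxy]-5-[(Z)-2-hydroxyethylidene]-1,4,4,6-tetramethyloctahydroazulen-3(2H)-one, via trimethylsilyl ether 19 (not isolated)
Conditions: Me3SiOTf (0.3 equiv), 2,6-di-tert-butyl-4-methylpyridine (0.5 equiv), CH2Cl2, −78 → −40 °C; then AcOH, THF/H2O, 0 °C
Reagents that add atoms: none
Why: Proposed new method: O-silylation of the 2,5-dihydrofuran by Me3SiOTf and heterolysis of its tertiary allylic C–O bond should give a 1,1-dimethylallyl cation whose CH2OSiMe3 arm is still cis to the cationic CMe2 carbon, and the tethered silyl enol ether should capture that carbon and return Me3SiOTf, so that the step is a catalytic isomerisation of 18 to 19 (the acetic acid work-up then frees the primary alcohol). The closest known reaction types are the Lewis-acid SN1 α-tert-alkylation of silyl enol ethers and allyl-cation-initiated cation–olefin cyclisations that end on an enol silane; new is a cyclic allylic ether as the cation source. The seven-membered ring closes in a 7-exo mode with respect to the enol ether double bond (enolexo) at the ring-proximal allyl terminus, since attack at the other terminus would need a nine-membered ring. The new stereocentre (the ring-fusion CH next to the ketone) is controlled by the neighbouring stereocentre that carries the tether, which can deliver the cation only to its own face and so gives the cis-fused bicyclo[5.3.0]decanone. The Z geometry of the exocyclic alkene is secured by the ring from which the cation is born, because rotation about the bond to the CH terminus would localise the charge on a secondary carbon and is slow. The step needs C–C bond formation to outrun proton loss from the cation and protodesilylation of the enol silane, which the hindered pyridine base, the low temperature and the intramolecular seven-membered closure are meant to secure.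

Step 14
Reactants: 20 hydroxy ketone
Product: 21 tosylhydrazone of 20
Conditions: TsNHNH2, EtOH, 50 °C
Reagents that add atoms: p-toluenesulfonyl hydrazide, Cc1ccc(cc1)S(=O)(=O)NN
Why: Condensation of the cyclopentanone with the sulfonyl hydrazide (hydrazone formation) prepares the helper carbonyl for reductive removal under conditions mild enough for the β-silyloxy group.

Step 15
Reactants: 21 tosylhydrazone
Product: 22 (2Z)-2-[(1R,3aR,6S,8aR)-1-[(tert-butyldimethylsilyl)oxy]-1,4,4,6-tetramethyloctahydroazulen-5(1H)-ylidene]ethan-1-ol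
Conditions: catecholborane, CHCl3, 0 °C; then NaOAc·3H2O, 60 °C
Reagents that add atoms: none
Why: Hydride reduction of the tosylhydrazone by catecholborane followed by loss of sulfinate and N2 from the diazene (Caglioti-type deoxygenation) should turn the helper carbonyl into CH2 without base strong enough to eliminate the β-silyloxy group.

Step 16
Reactants: 22 allylic alcohol
Product: 23 (Z)-allylic bromide of 22
Conditions: CBr4, PPh3, CH2Cl2, −20 °C
Reagents that add atoms: carbon tetrabromide, BrC(Br)(Br)Br
Why: Appel bromination of the primary allylic alcohol proceeds by SN2 displacement at CH2 and should keep the Z geometry, as with neryl-type alcohols.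

Step 17
Reactants: 24 (E)-geranylacetone
Product: 25 4-[(2R,3R)-3-{2-[(2R)-3,3-dimethyloxiran-2-yl]ethyl}-3-methyloxiran-2-yl]butan-2-one
Conditions: D-fructose-derived Shi ketone (0.4 equiv), KHSO5 (Oxone), K2CO3, Bu4NHSO4, MeCN/dimethoxymethane/aq. borate buffer (pH 10.5), 0 °C
Reagents that add atoms: potassium peroxymonosulfate, [K+].[O-]S(=O)(=O)OO
Why: Shi asymmetric epoxidation by the chiral dioxirane should epoxidise both trisubstituted alkenes from the same face, giving the (R,R) internal and (R) terminal epoxides.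

Step 18
Reactants: 25 bis-epoxy ketone
Product: 26 tert-butyldimethylsilyl enol ether of 25 (terminal enol ether)
Conditions: LiN(i-Pr)2, THF, −78 °C; t-BuMe2SiCl, DMPU, −78 → 0 °C
Reagents that add atoms: tert-butyldimethylsilyl chloride, CC(C)(C)[Si](C)(C)Cl
Why: Kinetic deprotonation of the methyl ketone at the methyl group and O-silylation give the terminal enol silane, and the epoxides tolerate the amide base at low temperature.

Step 19
Reactants: 26 bis-epoxy enol silane
Product: 27 (3R,5aR,9aR)-3-[(tert-butyldimethylsilyl)oxy]-2,2,5a-trimethyloctahydro-1-benzoxepin-7(2H)-one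
Conditions: t-BuMe2SiOTf (0.3 equiv), 2,6-di-tert-butyl-4-methylpyridine (0.5 equiv), CH2Cl2, −78 °C
Reagents that add atoms: none
Why: In this silyl-triflate-initiated tandem oxa-/carbacyclisation the silylated terminal epoxide should be opened at its tertiary carbon by the oxygen of the internal epoxide (oxepane), and the resulting epoxonium ion opened at its tertiary carbon with inversion by the enol silane (cyclohexanone), so that the E alkene geometry and the epoxide configurations become the trans ring fusion and the angular methyl group.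

Step 20
Reactants: 27 bicyclic ketone
Product: 28 (3R,5aR,9aR)-3-[(tert-butyldimethylsilyl)oxy]-2,2,5a-trimethyl-3,4,5,5a,6,9a-hexahydro-1-benzoxepin-7(2H)-one
Conditions: IBX (2.5 equiv), toluene/DMSO (2:1), 70 °C
Reagents that add atoms: none
Why: IBX dehydrogenation of the ketone can introduce the double bond only on the side away from the quaternary carbon, and the resulting enone blocks that α-position for the alkylation that follows.

Step 21
Reactants: 28 enone; 23 allylic bromide
Product: 29 C-6-alkylated enone (both C-6 epimers)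
Conditions: LiN(i-Pr)2, THF, −78 °C; then 23, DMPU, −78 → −20 °C
Reagents that add atoms: none
Why: Alkylation of the cross-conjugated lithium dienolate (α′-deprotonation is the only kinetic option) with the allylic bromide by SN2 joins the two halves with the Z alkene intact, and the new stereocentre is not controlled here but corrected in step 22.

Step 22
Reactants: 29 alkylated enone
Product: 31 (3R,5aR,6R,9aR)-3-[(tert-butyldimethylsilyl)oxy]-6-{(2Z)-2-[(1R,3aR,6S,8aR)-1-[(tert-butyldimethylsilyl)oxy]-1,4,4,6-tetramethyloctahydroazulen-5(1H)-ylidene]ethyl}-2,2,5a-trimethyloctahydro-1-benzoxepin-7(2H)-one, via ketone epimers 30 (not isolated)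
Conditions: H2 (1 atm), RhCl(PPh3)3 (5 mol%), benzene, 23 °C; then NaOMe (0.2 equiv), MeOH, 23 °C
Reagents that add atoms: none
Why: Homogeneous hydrogenation should reduce the disubstituted enone double bond and spare the hindered trisubstituted alkene, and base equilibration of the centre α to the ketone should then funnel both epimers into the one with the equatorial side chain (thermodynamic control).

Step 23
Reactants: 31 ketone
Product: 32 (3R,5aR,6R,7S,9aR)-tertiary alcohol (7-methyl-7-ol) of 31
Conditions: MeMgBr, CeCl3, THF, −78 → 0 °C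
Reagents that add atoms: methylmagnesium bromide, C[Mg]Br
Why: 1,2-Addition of the methylcerium reagent (which suppresses enolisation) should come from the equatorial direction, because the axial path is blocked by the 1,3-diaxial angular methyl group, and so gives the axial tertiary alcohol.

Step 24
Reactants: 32 bis-silyl ether
Product: 33 triol (3,7-diol of the benzoxepane and 1-ol of the hydroazulene)
Conditions: Bu4NF (excess), THF, 60 °C
Reagents that add atoms: none
Why: Fluoride desilylation should remove both the secondary and the hindered tertiary silyl ether on warming.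

Step 25
Reactants: 33 triol
Product: 34 target CNP0157787.1
Conditions: Dess–Martin periodinane, NaHCO3, CH2Cl2, 23 °C
Reagents that add atoms: none
Why: Dess–Martin oxidation converts the only secondary alcohol into the oxepanone ketone, while the two tertiary alcohols cannot be oxidised.

**Compound list**

1 | (R)-linalool, (3R)-3,7-dimethylocta-1,6-dien-3-ol | C=C[C@](C)(O)CCC=C(C)C | starting material
2 | (1R)-1-methylcyclopent-2-en-1-ol | C1=CCC[C@@]1(C)O | intermediate
3 | tert-butyldimethyl{[(1R)-1-methylcyclopent-2-en-1-yl]oxy}silane | C1=CCC[C@@]1(C)O[Si](C)(C)C(C)(C)C | intermediate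
4 | (4R)-4-[(tert-butyldimethylsilyl)oxy]-4-methylcyclopent-2-en-1-one | C1=CC(=O)C[C@@]1(C)O[Si](C)(C)C(C)(C)C | intermediate
5 | (3R)-5-methoxy-3-methyl-5-oxopentanoic acid (methyl hydrogen (R)-3-methylglutarate) | C[C@H](CC(=O)O)CC(=O)OC | starting material
6 | (3S)-5-hydroxy-3-methylpentanoic acid | C[C@H](CC(=O)O)CCO | intermediate
7 | (4S)-4-methyloxan-2-one | C[C@@H]1CC(=O)OCC1 | intermediate
8 | (4S)-3-[(dimethylamino)methyl]-4-methyloxan-2-one (C-3 epimers) | C[C@@H]1C(CN(C)C)C(=O)OCC1 | intermediate
9 | {[(4S)-4-methyl-2-oxooxan-3-yl]methyl}trimethylammonium iodide (C-3 epimers) | C[C@@H]1C(C[N+](C)(C)C)C(=O)OCC1.[I-] | intermediate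
10 | (4S)-4-methyl-3-methylideneoxan-2-one | C[C@@H]1C(=C)C(=O)OCC1 | intermediate
11 | (3S)-3,5-dimethyl-4-methylidenehexane-1,5-diol | C[C@H](C(=C)C(C)(C)O)CCO | intermediate
12 | (4S)-6-[(tert-butyldimethylsilyl)oxy]-2,4-dimethyl-3-methylidenehexan-2-ol | C[C@H](C(=C)C(C)(C)O)CCO[Si](C)(C)C(C)(C)C | intermediate
13 | tert-butyl{[(3S)-3,5-dimethyl-4-methylidene-5-(prop-2-en-1-yloxy)hexyl]oxy}dimethylsilane | C[C@H](C(=C)C(C)(C)OCC=C)CCO[Si](C)(C)C(C)(C)C | intermediate
14 | tert-butyl{[(3S)-3-(2,2-dimethyl-2,5-dihydrofuran-3-yl)butyl]oxy}dimethylsilane | C[C@H](C1=CCOC1(C)C)CCO[Si](C)(C)C(C)(C)C | intermediate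
15 | (3S)-3-(2,2-dimethyl-2,5-dihydrofuran-3-yl)butan-1-ol | C[C@H](C1=CCOC1(C)C)CCO | intermediate
16 | 3-[(2S)-4-bromobutan-2-yl]-2,2-dimethyl-2,5-dihydrofuran | C[C@H](C1=CCOC1(C)C)CCBr | intermediate
17 | [(3S)-3-(2,2-dimethyl-2,5-dihydrofuran-3-yl)butyl]magnesium bromide | C[C@H](C1=CCOC1(C)C)CC[Mg]Br | intermediate
18 | tert-butyl({(1R,5R)-5-[(3S)-3-(2,2-dimethyl-2,5-dihydrofuran-3-yl)butyl]-1-methyl-3-[(trimethylsilyl)oxy]cyclopent-3-en-1-yl}oxy)dimethylsilane | C[C@H](C1=CCOC1(C)C)CC[C@@H]2C=C(O[Si](C)(C)C)C[C@@]2(C)O[Si](C)(C)C(C)(C)C | intermediate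
19 | (1R,3aR,6S,8aR)-1-[(tert-butyldimethylsilyl)oxy]-1,4,4,6-tetramethyl-5-{(Z)-2-[(trimethylsilyl)oxy]ethylidene}octahydroazulen-3(2H)-one | C[C@H]1CC[C@@H]2[C@@H](C(=O)C[C@@]2(C)O[Si](C)(C)C(C)(C)C)C(C)(C)/C1=C\CO[Si](C)(C)C | intermediate
20 | (1R,3aR,6S,8aR)-1-[(tert-butyldimethylsilyl)oxy]-5-[(Z)-2-hydroxyethylidene]-1,4,4,6-tetramethyloctahydroazulen-3(2H)-one | C[C@H]1CC[C@@H]2[C@@H](C(=O)C[C@@]2(C)O[Si](C)(C)C(C)(C)C)C(C)(C)/C1=C\CO | intermediate
21 | 4-methylbenzenesulfonohydrazone of 20 | C[C@H]1CC[C@@H]2[C@@H](C(=NNS(=O)(=O)c3ccc(C)cc3)C[C@@]2(C)O[Si](C)(C)C(C)(C)C)C(C)(C)/C1=C\CO | intermediate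
22 | (2Z)-2-[(1R,3aR,6S,8aR)-1-[(tert-butyldimethylsilyl)oxy]-1,4,4,6-tetramethyloctahydroazulen-5(1H)-ylidene]ethan-1-ol | C[C@H]1CC[C@@H]2[C@@H](CC[C@@]2(C)O[Si](C)(C)C(C)(C)C)C(C)(C)/C1=C\CO | intermediate
23 | {[(1R,3aR,5Z,6S,8aR)-5-(2-bromoethylidene)-1,4,4,6-tetramethyldecahydroazulen-1-yl]oxy}(tert-butyl)dimethylsilane | C[C@H]1CC[C@@H]2[C@@H](CC[C@@]2(C)O[Si](C)(C)C(C)(C)C)C(C)(C)/C1=C\CBr | intermediate
24 | (5E)-6,10-dimethylundeca-5,9-dien-2-one (geranylacetone) | CC(=O)CC/C=C(\C)CCC=C(C)C | starting material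
25 | 4-[(2R,3R)-3-{2-[(2R)-3,3-dimethyloxiran-2-yl]ethyl}-3-methyloxiran-2-yl]butan-2-one | CC(=O)CC[C@H]1O[C@]1(C)CC[C@H]2OC2(C)C | intermediate
26 | tert-butyl({4-[(2R,3R)-3-{2-[(2R)-3,3-dimethyloxiran-2-yl]ethyl}-3-methyloxiran-2-yl]but-1-en-2-yl}oxy)dimethylsilane | C=C(O[Si](C)(C)C(C)(C)C)CC[C@H]1O[C@]1(C)CC[C@H]2OC2(C)C | intermediate
27 | (3R,5aR,9aR)-3-[(tert-butyldimethylsilyl)oxy]-2,2,5a-trimethyloctahydro-1-benzoxepin-7(2H)-one | C1[C@@]2(C)CC[C@@H](O[Si](C)(C)C(C)(C)C)C(C)(C)O[C@@H]2CCC1=O | intermediate
28 | (3R,5aR,9aR)-3-[(tert-butyldimethylsilyl)oxy]-2,2,5a-trimethyl-3,4,5,5a,6,9a-hexahydro-1-benzoxepin-7(2H)-one | C1[C@@]2(C)CC[C@@H](O[Si](C)(C)C(C)(C)C)C(C)(C)O[C@@H]2C=CC1=O | intermediate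
29 | enone 28 carrying at C-6 the (2Z)-2-[(1R,3aR,6S,8aR)-1-silyloxy-1,4,4,6-tetramethyloctahydroazulen-5(1H)-ylidene]ethyl group (C-6 epimers) | C[C@H]1CC[C@@H]2[C@@H](CC[C@@]2(C)O[Si](C)(C)C(C)(C)C)C(C)(C)/C1=C\CC1[C@@]2(C)CC[C@@H](O[Si](C)(C)C(C)(C)C)C(C)(C)O[C@@H]2C=CC1=O | intermediate
30 | 8,9-dihydro derivative of 29 (C-6 epimers) | C[C@H]1CC[C@@H]2[C@@H](CC[C@@]2(C)O[Si](C)(C)C(C)(C)C)C(C)(C)/C1=C\CC1[C@@]2(C)CC[C@@H](O[Si](C)(C)C(C)(C)C)C(C)(C)O[C@@H]2CCC1=O | intermediate
31 | (3R,5aR,6R,9aR)-3-[(tert-butyldimethylsilyl)oxy]-6-{(2Z)-2-[(1R,3aR,6S,8aR)-1-[(tert-butyldimethylsilyl)oxy]-1,4,4,6-tetramethyloctahydroazulen-5(1H)-ylidene]ethyl}-2,2,5a-trimethyloctahydro-1-benzoxepin-7(2H)-one | C[C@H]1CC[C@@H]2[C@@H](CC[C@@]2(C)O[Si](C)(C)C(C)(C)C)C(C)(C)/C1=C\C[C@@H]1[C@@]2(C)CC[C@@H](O[Si](C)(C)C(C)(C)C)C(C)(C)O[C@@H]2CCC1=O | intermediate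
32 | (3R,5aR,6R,7S,9aR)-3-[(tert-butyldimethylsilyl)oxy]-6-{(2Z)-2-[(1R,3aR,6S,8aR)-1-[(tert-butyldimethylsilyl)oxy]-1,4,4,6-tetramethyloctahydroazulen-5(1H)-ylidene]ethyl}-2,2,5a,7-tetramethyldecahydro-1-benzoxepin-7-ol | C[C@H]1CC[C@@H]2[C@@H](CC[C@@]2(C)O[Si](C)(C)C(C)(C)C)C(C)(C)/C1=C\C[C@@H]1[C@@]2(C)CC[C@@H](O[Si](C)(C)C(C)(C)C)C(C)(C)O[C@@H]2CC[C@]1(C)O | intermediate
33 | (3R,5aR,6R,7S,9aR)-6-{(2Z)-2-[(1R,3aR,6S,8aR)-1-hydroxy-1,4,4,6-tetramethyloctahydroazulen-5(1H)-ylidene]ethyl}-2,2,5a,7-tetramethyldecahydro-1-benzoxepine-3,7-diol | C[C@H]1CC[C@@H]2[C@@H](CC[C@@]2(C)O)C(C)(C)/C1=C\C[C@@H]1[C@@]2(C)CC[C@@H](O)C(C)(C)O[C@@H]2CC[C@]1(C)O | intermediate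
34 | (5aR,6R,7S,9aR)-7-hydroxy-6-{(2Z)-2-[(1R,3aR,6S,8aR)-1-hydroxy-1,4,4,6-tetramethyloctahydroazulen-5(1H)-ylidene]ethyl}-2,2,5a,7-tetramethyloctahydro-1-benzoxepin-3(2H)-one (CNP0157787.1) | C[C@H]1CC[C@@H]2[C@@H](CC[C@@]2(C)O)C(C)(C)/C1=C\C[C@@H]1[C@@]2(C)CCC(=O)C(C)(C)O[C@@H]2CC[C@]1(C)O | target

Total step count: 25. Longest linear sequence: 18 steps (from 5 through steps 4–16, then steps 21–25).

**Steps most likely to fail**

Step 13 (proposed new method). The ring-opened allyl cation may be recaptured by its own silyloxy arm, or lose a proton to give a diene, faster than the hindered C–C bond forms; the enol silane may also be protodesilylated before the ring opens. The fallback is a precedented reaction type, the Lewis-acid SN1 alkylation of an enol silane by an acyclic tertiary allylic ether, with the Z geometry set earlier in the sequence by a butenolide ring. It leaves the route at 14. Allylic oxidation of the ring CH2–O group (CrO3·3,5-dimethylpyrazole, CH2Cl2, −20 °C) gives the butenolide 4-{(2S)-4-[(tert-butyldimethylsilyl)oxy]butan-2-yl}-5,5-dimethylfuran-2(5H)-one F1. LiAlH4 (Et2O, 0 °C) opens it to (2Z)-3-{(2S)-4-[(tert-butyldimethylsilyl)oxy]butan-2-yl}-4-methylpent-2-ene-1,4-diol F2, which keeps the ring geometry. t-BuPh2SiCl/imidazole silylates the primary allylic hydroxyl to give the tertiary alcohol F3, and KH/MeI gives the tertiary allylic methyl ether F4. HF·pyridine buffered with pyridine removes only the primary alkyl silyl group to give the alcohol F5, and CBr4/PPh3 gives the bromide F6. Mg, then CuBr·SMe2/Me3SiCl and enone 4 as in step 12, give the enol silane F7. Me3SiOTf (or TiCl4) in CH2Cl2 at −78 °C ionises the methyl ether irreversibly and closes the seven-membered ring to the silyl-protected ketone F8. Bu4NF (THF, 0 °C) then returns the route to 20.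

Step 12. Addition at the β-carbon next to the quaternary centre may be slow, and facial selectivity may be poor; the magnesium enolate may also expel the silyloxy group. The fallback replaces the organocopper addition by a radical conjugate addition and a separate kinetic enolisation. It sets out from 16 and 4: (Me3Si)3SiH/AIBN (toluene, 80 °C, Giese reaction) adds the primary radical anti to the silyloxy group to give the ketone (3R,4R)-4-[(tert-butyldimethylsilyl)oxy]-3-[(3S)-3-(2,2-dimethyl-2,5-dihydrofuran-3-yl)butyl]-4-methylcyclopentan-1-one F9. LiN(i-Pr)2/Me3SiCl (THF, −78 °C) then silylates the kinetic enolate at the CH2 group remote from the quaternary carbon and returns the route to 18.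

Step 23. Facial selectivity of the methyl addition may be poor, or the hindered ketone may enolise instead of adding. The fallback builds the carbinol through an epoxide. From 31, dimethylsulfoxonium methylide (Me3S(O)I, NaH, DMSO, Corey–Chaykovsky reaction) adds reversibly and delivers the equatorial C–C bond, giving the spiro-epoxide with axial oxygen F10. LiBHEt3 (THF, 0 °C) opens the epoxide at its CH2 terminus and returns the route to 32.

**Further compounds**

F1 | step 13 | 4-{(2S)-4-[(tert-butyldimethylsilyl)oxy]butan-2-yl}-5,5-dimethylfuran-2(5H)-one | C[C@H](C1=CC(=O)OC1(C)C)CCO[Si](C)(C)C(C)(C)C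
F2 | step 13 | (2Z)-3-{(2S)-4-[(tert-butyldimethylsilyl)oxy]butan-2-yl}-4-methylpent-2-ene-1,4-diol | C[C@H](/C(=C/CO)C(C)(C)O)CCO[Si](C)(C)C(C)(C)C
F3 | step 13 | (3Z)-3-{(2S)-4-[(tert-butyldimethylsilyl)oxy]butan-2-yl}-5-[(tert-butyldiphenylsilyl)oxy]-2-methylpent-3-en-2-ol | C[C@H](/C(=C/CO[Si](c1ccccc1)(c1ccccc1)C(C)(C)C)C(C)(C)O)CCO[Si](C)(C)C(C)(C)C
F4 | step 13 | tert-butyl{[(3S,4Z)-6-[(tert-butyldiphenylsilyl)oxy]-4-(2-methoxypropan-2-yl)-3-methylhex-4-en-1-yl]oxy}dimethylsilane | C[C@H](/C(=C/CO[Si](c1ccccc1)(c1ccccc1)C(C)(C)C)C(C)(C)OC)CCO[Si](C)(C)C(C)(C)C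
F5 | step 13 | (3S,4Z)-6-[(tert-butyldiphenylsilyl)oxy]-4-(2-methoxypropan-2-yl)-3-methylhex-4-en-1-ol | C[C@H](/C(=C/CO[Si](c1ccccc1)(c1ccccc1)C(C)(C)C)C(C)(C)OC)CCO
F6 | step 13 | {[(2Z,4S)-6-bromo-3-(2-methoxypropan-2-yl)-4-methylhex-2-en-1-yl]oxy}(tert-butyl)diphenylsilane | C[C@H](/C(=C/CO[Si](c1ccccc1)(c1ccccc1)C(C)(C)C)C(C)(C)OC)CCBr
F7 | step 13 | trimethylsilyl enol ether from F6 and 4 (acyclic analogue of 18) | C[C@H](/C(=C/CO[Si](c1ccccc1)(c1ccccc1)C(C)(C)C)C(C)(C)OC)CC[C@@H]2C=C(O[Si](C)(C)C)C[C@@]2(C)O[Si](C)(C)C(C)(C)C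
F8 | step 13 | tert-butyldiphenylsilyl ether of 20 | C[C@H]1CC[C@@H]2[C@@H](C(=O)C[C@@]2(C)O[Si](C)(C)C(C)(C)C)C(C)(C)/C1=C\CO[Si](c1ccccc1)(c1ccccc1)C(C)(C)C
F9 | step 12 | (3R,4R)-4-[(tert-butyldimethylsilyl)oxy]-3-[(3S)-3-(2,2-dimethyl-2,5-dihydrofuran-3-yl)butyl]-4-methylcyclopentan-1-one | C[C@H](C1=CCOC1(C)C)CC[C@@H]2CC(=O)C[C@@]2(C)O[Si](C)(C)C(C)(C)C
F10 | step 23 | spiro-epoxide of 31 at the ketone carbon (axial oxygen, equatorial CH2) | C[C@H]1CC[C@@H]2[C@@H](CC[C@@]2(C)O[Si](C)(C)C(C)(C)C)C(C)(C)/C1=C\C[C@@H]1[C@@]2(C)CC[C@@H](O[Si](C)(C)C(C)(C)C)C(C)(C)O[C@@H]2CC[C@@]13CO3
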